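**Plan**

- Retrosynthesis: the O–CH3 bond of a ring A methyl ether is cut first. Next come the two C–Br bonds of ring B (C3'–Br, C6'–Br) together with the aromaticity of that ring, and last the ether bond between the ring A oxygen and C2 of a cyclohexenone.
- Enabling feature: ring B carries OH at C1', the aryl ether oxygen at C2' and bromines at C3' and C6', so the halogens flank the two adjacent oxygen-bearing carbons. These two carbons are the enol-ether β-carbon (C3) and the α'-carbon (C6) of a 2-aryloxycyclohex-2-en-1-one. Direct bromination of a 2-aryloxyphenol would instead place a bromine para to the hydroxyl (C4').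
- Forward: ring A is bought complete as 3,5-dibromosalicylaldehyde. Its phenol is methylated and the formyl group is turned into a hydroxyl. That phenol is joined to C2 of 2,3-epoxycyclohexanone (from 2-cyclohexen-1-one) to give the aryl enol ether enone.
- Ring B is never closed: its six carbons come intact from cyclohexenone and are brominated and aromatized in one operation. BBr3 then frees the ring A phenol.
- Stereochemistry: the target has no stereocentre. The two centres of the racemic epoxy ketone disappear in the dehydration of step 4.

Key step: step 5

Remark on the chemistry: the epoxy ketone of step 3 is made and used as the racemate (one enantiomer is drawn in the SMILES), and phenols are written in the neutral form obtained after work-up.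

**Route**

Step 1
Reactants: 1 3,5-dibromosalicylaldehyde (3,5-dibromo-2-hydroxybenzaldehyde)
Product: 2 3,5-dibromo-2-methoxybenzaldehyde
Conditions: MeI, K2CO3, DMF, rt
Reagents that add atoms: iodomethane, CI
Why: Williamson O-methylation (SN2 on MeI) of an acidic ortho-substituted phenol; the aldehyde and the aryl bromides are inert, and the methyl ether leaves ring A with a single nucleophilic oxygen after step 2.

Step 2
Reactants: 2 3,5-dibromo-2-methoxybenzaldehyde
Product: 4 3,5-dibromo-2-methoxyphenol, via aryl formate 3 (not isolated)
Conditions: mCPBA, CH2Cl2, 40 °C; aqueous NaHCO3 wash; then K2CO3 (cat.), MeOH, rt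
Reagents that add atoms: 3-chloroperoxybenzoic acid (mCPBA), O=C(OO)c1cccc(Cl)c1
Why: Baeyer–Villiger (Dakin-type) oxidation of an ortho-alkoxybenzaldehyde, in which the ortho methoxy group favours aryl over hydride migration in the Criegee intermediate; the labile formate 3 is methanolysed without isolation.

Step 3
Reactants: 5 2-cyclohexen-1-one
Product: 6 2,3-epoxycyclohexan-1-one (7-oxabicyclo[4.1.0]heptan-2-one), racemic
Conditions: 30% aq. H2O2, NaOH (cat.), MeOH, 0 °C
Reagents that add atoms: hydrogen peroxide, OO
Why: Weitz–Scheffer nucleophilic epoxidation of an enone (conjugate addition of hydroperoxide, then ring closure on the O–O bond); the cis-fused racemate suffices because both stereocentres are lost in step 4.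

Step 4
Reactants: 4 3,5-dibromo-2-methoxyphenol; 6 2,3-epoxycyclohexan-1-one
Product: 8 2-(3,5-dibromo-2-methoxyphenoxy)cyclohex-2-en-1-one, via hydroxy ketone 7 (not isolated)
Conditions: Cs2CO3 (0.3 equiv), 6 (1.5 equiv), DMF, 70 °C
Reagents that add atoms: none
Why: Phenoxide opening of an α,β-epoxy ketone at the carbonyl-activated α-carbon (SN2, inversion) followed by E1cB loss of the β-hydroxyl, the established way to 2-aryloxy and 2-arylthio enones; the base is catalytic because the alkoxide and hydroxide formed regenerate phenoxide.

Step 5
Reactants: 8 2-(3,5-dibromo-2-methoxyphenoxy)cyclohex-2-en-1-one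
Product: 12 3,6-dibromo-2-(3,5-dibromo-2-methoxyphenoxy)phenol, via 3-bromo enone 9 (not isolated), via tribromo enone 10 (not isolated), via dienone tautomer 11 (not isolated)
Conditions: Br2 (3.0 equiv), AcOH, 15 to 45 °C; evaporate; then Li2CO3, DMF, 90 °C
Reagents that add atoms: bromine, BrBr
Why: Proposed new method: electrophilic bromine attacks C3, the β-carbon of the aryl enol ether, the oxocarbenium ion at C2 loses the C3 proton to give 9, and HBr-catalysed enolization toward C6, the only enolizable α-position, brings in two further bromines to give 10. Li2CO3 then removes HBr across C5–C6, and the cross-conjugated dienone 11 becomes the phenol by a proton shift from C4 to oxygen. The closest known reaction type is the bromination–dehydrobromination of cyclohexanones, cyclohexenones and cyclohexane-1,2-diones to ortho-bromophenols and bromocatechols; a substrate with an aryl enol ether at C2 has not been taken through it. No ring closes and no stereocentre is formed; the two C–Br bonds at C3 and C6 are the bonds made. The step needs site selectivity for C3 and C6 over C4 and C5 and a stop at two ring B bromines: the enol ether directs to C3, the carbonyl to C6, and all bromine is consumed at the non-aromatic stage before the base unveils the phenol, so the free para position of 12 should never meet Br2. Ring A, with two bromines and no free hydroxyl, should stay untouched.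

Step 6
Reactants: 12 3,6-dibromo-2-(3,5-dibromo-2-methoxyphenoxy)phenol
Product: 13 3,6-dibromo-2-(3,5-dibromo-2-hydroxyphenoxy)phenol (target)
Conditions: BBr3 (3 equiv), CH2Cl2, −78 °C to rt; then H2O
Reagents that add atoms: none
Why: Lewis-acid demethylation of an aryl methyl ether with BBr3 (aryloxyborane formation, bromide attack on the methyl group); the diaryl ether and the aryl bromides are stable, and the free ring B phenol only consumes extra reagent.

**Compound list**

1 | 3,5-dibromosalicylaldehyde | O=Cc1cc(Br)cc(Br)c1O | starting material
2 | 3,5-dibromo-2-methoxybenzaldehyde | O=Cc1cc(Br)cc(Br)c1OC | intermediate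
3 | 3,5-dibromo-2-methoxyphenyl formate | O=COc1cc(Br)cc(Br)c1OC | intermediate
4 | 3,5-dibromo-2-methoxyphenol | COc1c(Br)cc(Br)cc1O | intermediate
5 | 2-cyclohexen-1-one | O=C1C=CCCC1 | starting material
6 | 2,3-epoxycyclohexan-1-one, cis-fused, racemic (one enantiomer drawn) | O=C1CCC[C@@H]2O[C@H]12 | intermediate
7 | trans-2-(3,5-dibromo-2-methoxyphenoxy)-3-hydroxycyclohexan-1-one, racemic (one enantiomer drawn) | O=C1CCC[C@H](O)[C@H]1Oc1cc(Br)cc(Br)c1OC | intermediate
8 | 2-(3,5-dibromo-2-methoxyphenoxy)cyclohex-2-en-1-one | COc1c(Br)cc(Br)cc1OC1=CCCCC1=O | intermediate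
9 | 3-bromo-2-(3,5-dibromo-2-methoxyphenoxy)cyclohex-2-en-1-one | COc1c(Br)cc(Br)cc1OC1=C(Br)CCCC1=O | intermediate
10 | 3,6,6-tribromo-2-(3,5-dibromo-2-methoxyphenoxy)cyclohex-2-en-1-one | COc1c(Br)cc(Br)cc1OC1=C(Br)CCC(Br)(Br)C1=O | intermediate
11 | 3,6-dibromo-2-(3,5-dibromo-2-methoxyphenoxy)cyclohexa-2,5-dien-1-one | COc1c(Br)cc(Br)cc1OC1=C(Br)CC=C(Br)C1=O | intermediate
12 | 3,6-dibromo-2-(3,5-dibromo-2-methoxyphenoxy)phenol | COc1c(Br)cc(Br)cc1Oc1c(Br)ccc(Br)c1O | intermediate
13 | 3,6-dibromo-2-(3,5-dibromo-2-hydroxyphenoxy)phenol | Oc1c(Br)cc(Br)cc1Oc1c(Br)ccc(Br)c1O | target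

**Summary**

Total step count: 6. Longest linear sequence: 5 steps (1 → 2 → 4 → 8 → 12 → 13, steps 1, 2, 4, 5 and 6); the cyclohexenone branch (step 3) joins at step 4.

**Steps most likely to fail**

Step 5 (the step that goes beyond known chemistry).
- What may go wrong: bromination at the allylic C4 through the extended dienol may compete with the second bromination at C6. The third bromination may stay incomplete. During the base stage the gem-dibromide may transfer bromine to the phenoxide. Each of these would scramble the halogen pattern of ring B.
- Fallback, using known chemistry, sets out from phenol 4 and brings in the ring B carbons already aromatic. SNAr of the phenoxide of 4 on commercial 3,6-dibromo-2-fluorobenzaldehyde (K2CO3, DMF, 90 °C; fluoride activated by the ortho formyl group) should give 3,6-dibromo-2-(3,5-dibromo-2-methoxyphenoxy)benzaldehyde F1. Baeyer–Villiger oxidation with mCPBA in CH2Cl2 should give 3,6-dibromo-2-(3,5-dibromo-2-methoxyphenoxy)phenyl formate F2. Methanolysis (K2CO3, MeOH) returns to the route at 12.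

Step 4.
- What may go wrong: base-induced isomerization and self-condensation of the epoxy ketone may outrun attack by the hindered, weakly nucleophilic phenoxide, and the dehydration may stall at the hydroxy ketone stage.
- Fallback sets out from 4 and builds the oxygenated ring from a 1,3-dione, which fixes the position of the double bond. Insertion of the carbenoid from 2-diazocyclohexane-1,3-dione F3 (made from cyclohexane-1,3-dione by diazo transfer with 4-acetamidobenzenesulfonyl azide and Et3N) into the phenol O–H bond, catalysed by Rh2(OAc)4 in warm benzene, should give 2-(3,5-dibromo-2-methoxyphenoxy)cyclohexane-1,3-dione F4, largely enolized. Ph3PBr2 and Et3N in CH2Cl2 should convert the enol into the vinylogous acyl bromide, which is 3-bromo enone 9. The route is rejoined at 9 inside step 5, which then needs two instead of three equivalents of Br2 before the Li2CO3 stage.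

Step 2.
- What may go wrong: on the electron-poor dibromo ring, hydride migration in the Criegee intermediate may compete with aryl migration, so that the aldehyde is over-oxidized to the carboxylic acid level instead of giving the formate.
- Fallback sets out from aldehyde 2 and removes the migrating hydrogen. MeMgBr (THF, −20 °C) should give 1-(3,5-dibromo-2-methoxyphenyl)ethan-1-ol F5 (racemic). Dess–Martin periodinane should give 1-(3,5-dibromo-2-methoxyphenyl)ethan-1-one F6. Baeyer–Villiger oxidation (mCPBA, CF3CO2H, CH2Cl2), in which only aryl or methyl can migrate, should give 3,5-dibromo-2-methoxyphenyl acetate F7. K2CO3 in MeOH returns to the route at 4.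

**Further compounds**

F1 | step 5 | 3,6-dibromo-2-(3,5-dibromo-2-methoxyphenoxy)benzaldehyde | COc1c(Br)cc(Br)cc1Oc1c(Br)ccc(Br)c1C=O
F2 | step 5 | 3,6-dibromo-2-(3,5-dibromo-2-methoxyphenoxy)phenyl formate | COc1c(Br)cc(Br)cc1Oc1c(Br)ccc(Br)c1OC=O
F3 | step 4 | 2-diazocyclohexane-1,3-dione | [N-]=[N+]=C1C(=O)CCCC1=O
F4 | step 4 | 2-(3,5-dibromo-2-methoxyphenoxy)cyclohexane-1,3-dione | COc1c(Br)cc(Br)cc1OC1C(=O)CCCC1=O
F5 | step 2 | 1-(3,5-dibromo-2-methoxyphenyl)ethan-1-ol, racemic | COc1c(Br)cc(Br)cc1C(C)O
F6 | step 2 | 1-(3,5-dibromo-2-methoxyphenyl)ethan-1-one | COc1c(Br)cc(Br)cc1C(C)=O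
F7 | step 2 | 3,5-dibromo-2-methoxyphenyl acetate | COc1c(Br)cc(Br)cc1OC(C)=O
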